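## Retrosynthetic overview
1. Last disconnection is the C4–ring A bond. It leads to the enol triflate of a 3-methoxytetronic acid and 4-iodophenol, joined by a base-free nickel-catalysed electroreductive cross-electrophile coupling.
2. The butenolide is the only ring made, since both benzene rings are bought. Its C3–C4 bond comes from Dieckmann closure of an O-methoxyacetyl aryl-lactate ester.
3. The ring B–prenyl bond comes from a photo-Claisen [1,3] shift of an O-prenyl ether. One alkylation with prenyl bromide installs both this ether and the ester used in the Dieckmann step.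
4. The C5–O1 bond and the C5 stereocentre come from D-tyrosine by deaminative acyloxylation in methoxyacetic acid with net retention. No protecting groups are used.

Assumption: C2–C5 are the furan-2(5H)-one atoms (C2 carbonyl, C3 OMe, C4 aryl, C5 stereocentre). Ring A is the 4-hydroxyphenyl group on C4 and ring B is the prenylated benzyl ring. The stereocentre in the given SMILES is (R), which maps onto D-tyrosine with retention.

## Route

Step 1
Reactants: 1 D-tyrosine; 2 methoxyacetic acid
Product: 4 (R)-3-(4-hydroxyphenyl)-2-(2-methoxyacetoxy)propanoic acid, via alpha-lactone 3 (not isolated)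
Conditions: NaNO2 (2 equiv, in portions), neat 2 (15 equiv), N2, 10 to 23 °C, 6 h
Reagents that add atoms: none
Why: This is the known NaNO2/carboxylic acid deaminative acyloxylation of alpha-amino acids, in which the carboxylate expels N2 with inversion to give 3 and 2 opens 3 with a second inversion, so the (R) centre of 1 is kept by net retention and becomes C5.

Step 2
Reactants: 4 (R)-3-(4-hydroxyphenyl)-2-(2-methoxyacetoxy)propanoic acid; 5 prenyl bromide (1-bromo-3-methylbut-2-ene)
Product: 6 3-methylbut-2-en-1-yl (R)-2-(2-methoxyacetoxy)-3-[4-(3-methylbut-2-en-1-yloxy)phenyl]propanoate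
Conditions: 5 (2.3 equiv), K2CO3 (2.5 equiv), DMF, 0 to 23 °C, 12 h
Reagents that add atoms: none
Why: Williamson ether synthesis and carboxylate SN2 alkylation run together in a polar aprotic solvent, where O-alkylation dominates and the weak base does not touch the alpha-stereocentre.

Step 3
Reactants: 6 3-methylbut-2-en-1-yl (R)-2-(2-methoxyacetoxy)-3-[4-(3-methylbut-2-en-1-yloxy)phenyl]propanoate
Product: 8 3-methylbut-2-en-1-yl (R)-3-[4-hydroxy-3-(3-methylbut-2-en-1-yl)phenyl]-2-(2-methoxyacetoxy)propanoate, via ortho-dienone 7 (not isolated)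
Conditions: hν (254 nm, low-pressure Hg lamp, quartz flow coil), degassed MeOH (0.01 M), 20 °C, to about 70% conversion, recovered 6 recycled
Reagents that add atoms: none
Why: In this photo-Claisen rearrangement the excited aryl ether homolyses its O–CH2 bond and the caged phenoxyl/prenyl pair recombines at the free ortho carbon through the unhindered primary terminus (para position blocked) to give 7, which tautomerises to 8, while MeOH hydrogen bonding suppresses later photocyclisation to the chroman and the remote stereocentre is untouched.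

Step 4
Reactants: 8 3-methylbut-2-en-1-yl (R)-3-[4-hydroxy-3-(3-methylbut-2-en-1-yl)phenyl]-2-(2-methoxyacetoxy)propanoate
Product: 9 (R)-4-hydroxy-5-[4-hydroxy-3-(3-methylbut-2-en-1-yl)benzyl]-3-methoxyfuran-2(5H)-one
Conditions: LiN(SiMe3)2 (3.3 equiv), THF, −78 to −20 °C, 2 h; then cold 1 M HCl
Reagents that add atoms: none
Why: In this Dieckmann condensation, a closure well established for alkoxyacetates of alpha-hydroxy esters, chelation-assisted kinetic deprotonation of the unhindered methoxyacetate CH2 is followed by 5-exo attack on the prenyl ester and loss of prenoxide, and the tetronate anion formed at once shields C5–H from epimerisation.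

Step 5
Reactants: 9 (R)-4-hydroxy-5-[4-hydroxy-3-(3-methylbut-2-en-1-yl)benzyl]-3-methoxyfuran-2(5H)-one
Product: 10 (R)-2-[4-hydroxy-3-(3-methylbut-2-en-1-yl)benzyl]-4-methoxy-5-oxo-2,5-dihydrofuran-3-yl trifluoromethanesulfonate
Conditions: Tf2O (1.05 equiv), iPr2NEt (1.05 equiv), CH2Cl2, −78 °C, 30 min
Reagents that add atoms: trifluoromethanesulfonic anhydride, O=S(=O)(OS(=O)(=O)C(F)(F)F)C(F)(F)F
Why: This is O-sulfonylation of a vinylogous acid, in which one equivalent of amine ionises only the tetronic acid OH (pKa about 4 to 5) while the phenol (pKa about 10) stays neutral and inert to Tf2O at −78 °C.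

Step 6
Reactants: 10 (R)-2-[4-hydroxy-3-(3-methylbut-2-en-1-yl)benzyl]-4-methoxy-5-oxo-2,5-dihydrofuran-3-yl trifluoromethanesulfonate; 11 4-iodophenol
Product: 12 (R)-5-[4-hydroxy-3-(3-methylbut-2-en-1-yl)benzyl]-4-(4-hydroxyphenyl)-3-methoxyfuran-2(5H)-one (target)
Conditions: undivided cell, Zn anode, graphite-felt cathode, NiBr2·dme (10 mol %), 4,4'-di-tert-butyl-2,2'-bipyridine (12 mol %), 11 (2 equiv), n-Bu4NBF4 (0.1 M), DMF, 5 mA constant current until 10 is consumed (about 3 F/mol), 20 °C, Ar
Reagents that add atoms: none
Why: Proposed new method: electroreductive nickel cross-electrophile coupling of a tetronate enol triflate that carries a base-labile gamma-stereocentre with an unprotected iodophenol; cathodically formed zerovalent nickel inserts first into the weak C–I bond of 11, one-electron reduction gives an electron-rich aryl monovalent-nickel species that prefers the strongly electron-poor vinylogous acyl triflate 10 over a second electron-rich 11, and reductive elimination from trivalent nickel forms the C4–ring A bond; no base is present and the cathode is held near the nickel reduction potential, so C5–H, the prenyl group and both phenols are untouched and (R) is kept; the closest known reaction types are nickel/bipyridine electroreductive aryl halide–vinyl halide coupling with a sacrificial anode and palladium cross-coupling of tetronate triflates.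

## Compound list
1 | D-tyrosine | N[C@H](Cc1ccc(O)cc1)C(=O)O | starting material
2 | methoxyacetic acid | COCC(=O)O | starting material
3 | (S)-3-(4-hydroxybenzyl)oxiran-2-one (alpha-lactone) | O1[C@@H](Cc2ccc(O)cc2)C1=O | intermediate
4 | (R)-3-(4-hydroxyphenyl)-2-(2-methoxyacetoxy)propanoic acid | COCC(=O)O[C@H](Cc1ccc(O)cc1)C(=O)O | intermediate
5 | prenyl bromide (1-bromo-3-methylbut-2-ene) | CC(C)=CCBr | starting material
6 | 3-methylbut-2-en-1-yl (R)-2-(2-methoxyacetoxy)-3-[4-(3-methylbut-2-en-1-yloxy)phenyl]propanoate | COCC(=O)O[C@H](Cc1ccc(OCC=C(C)C)cc1)C(=O)OCC=C(C)C | intermediate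
7 | 3-methylbut-2-en-1-yl (2R)-2-(2-methoxyacetoxy)-3-[3-(3-methylbut-2-en-1-yl)-4-oxocyclohexa-1,5-dien-1-yl]propanoate (ortho-dienone, both epimers at the ring sp3 carbon) | O=C1C=CC(C[C@@H](OC(=O)COC)C(=O)OCC=C(C)C)=CC1CC=C(C)C | intermediate
8 | 3-methylbut-2-en-1-yl (R)-3-[4-hydroxy-3-(3-methylbut-2-en-1-yl)phenyl]-2-(2-methoxyacetoxy)propanoate | COCC(=O)O[C@H](Cc1ccc(O)c(CC=C(C)C)c1)C(=O)OCC=C(C)C | intermediate
9 | (R)-4-hydroxy-5-[4-hydroxy-3-(3-methylbut-2-en-1-yl)benzyl]-3-methoxyfuran-2(5H)-one | COC1=C(O)[C@@H](Cc2ccc(O)c(CC=C(C)C)c2)OC1=O | intermediate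
10 | (R)-2-[4-hydroxy-3-(3-methylbut-2-en-1-yl)benzyl]-4-methoxy-5-oxo-2,5-dihydrofuran-3-yl trifluoromethanesulfonate | COC1=C(OS(=O)(=O)C(F)(F)F)[C@@H](Cc2ccc(O)c(CC=C(C)C)c2)OC1=O | intermediate
11 | 4-iodophenol | Oc1ccc(I)cc1 | starting material
12 | (R)-5-[4-hydroxy-3-(3-methylbut-2-en-1-yl)benzyl]-4-(4-hydroxyphenyl)-3-methoxyfuran-2(5H)-one | COC1=C(c2ccc(O)cc2)[C@@H](Cc2ccc(O)c(CC=C(C)C)c2)OC1=O | target

## Step count and risks
Total step count: 6. Longest linear sequence: 6 (1 to 12).

**Step 1.**
- Risk: nitrosation or nitration of the free phenol ring, capture of 3 by the water that forms, and aryl participation that could erode the ee.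
- Fallback: it sets out from 1 and comes back at 6. Diazotise 1 in aqueous H2SO4 with NaNO2 at 0 °C to give (R)-2-hydroxy-3-(4-hydroxyphenyl)propanoic acid F1, a long-established retentive hydrolysis. Alkylate the carboxylate and the phenol of F1 with 5 and K2CO3 in DMF to give 3-methylbut-2-en-1-yl (R)-2-hydroxy-3-[4-(3-methylbut-2-en-1-yloxy)phenyl]propanoate F2. Acylate the free secondary alcohol with methoxyacetyl chloride and pyridine in CH2Cl2 at 0 °C to reach 6.

**Step 3.**
- Risk: cage escape to the free phenol, recombination at the tertiary prenyl terminus or at the blocked para carbon, and secondary photocyclisation of 8. The expected yield is only moderate.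
- Fallback: it sets out from 4 and comes back at 9, replacing radical-pair chemistry by halogenation and cross-coupling.
  - Iodinate 4 ortho to the phenol with N-iodosuccinimide (MeCN, catalytic TsOH) to give (R)-3-(4-hydroxy-3-iodophenyl)-2-(2-methoxyacetoxy)propanoic acid F3.
  - Esterify only the acid with Me3SiCHN2 (toluene/MeOH, 0 °C) to give methyl (R)-3-(4-hydroxy-3-iodophenyl)-2-(2-methoxyacetoxy)propanoate F4.
  - Run a Stille coupling with tributyl(3-methylbut-2-en-1-yl)stannane and Pd(PPh3)4 in DMF at 80 °C to give methyl (R)-3-[4-hydroxy-3-(3-methylbut-2-en-1-yl)phenyl]-2-(2-methoxyacetoxy)propanoate F5.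
  - Submit F5 to the conditions of step 4, where methoxide leaves instead of prenoxide, to give 9.

**Step 6 (the proposed new step).**
- Risk: homocoupling of either partner, hydrodetriflation of 10 by phenolic protons, and O-attack of cathodically formed phenoxide on 10.
- Fallback: it sets out from 10 and comes back at 12, using known chemistry. Run a Suzuki–Miyaura coupling of 10 with 4-hydroxyphenylboronic acid, PdCl2(dppf) (5 mol %) and NaHCO3 in THF/H2O at 40 °C. The weak base limits epimerisation at C5 and phenoxide attack on C4. This fallback makes no new compound (F0).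

## Further compounds
F1 | step 1 | (R)-2-hydroxy-3-(4-hydroxyphenyl)propanoic acid | O[C@H](Cc1ccc(O)cc1)C(=O)O
F2 | step 1 | 3-methylbut-2-en-1-yl (R)-2-hydroxy-3-[4-(3-methylbut-2-en-1-yloxy)phenyl]propanoate | O[C@H](Cc1ccc(OCC=C(C)C)cc1)C(=O)OCC=C(C)C
F3 | step 3 | (R)-3-(4-hydroxy-3-iodophenyl)-2-(2-methoxyacetoxy)propanoic acid | COCC(=O)O[C@H](Cc1ccc(O)c(I)c1)C(=O)O
F4 | step 3 | methyl (R)-3-(4-hydroxy-3-iodophenyl)-2-(2-methoxyacetoxy)propanoate | COCC(=O)O[C@H](Cc1ccc(O)c(I)c1)C(=O)OC
F5 | step 3 | methyl (R)-3-[4-hydroxy-3-(3-methylbut-2-en-1-yl)phenyl]-2-(2-methoxyacetoxy)propanoate | COCC(=O)O[C@H](Cc1ccc(O)c(CC=C(C)C)c1)C(=O)OC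
F0 | step 6 | none | none
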